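**Strategy.** The pyran ring (O1, C2, C3, C4, C4a, C8a) is disconnected as an isomer of a prenylquinone. O1 on C8a stands para to the free C6 hydroxyl, and the C3=C4 alkene is attached at C4a, ortho to O1, so the 6-hydroxychromene is a tautomer of 2-methoxy-3,6-di(indol-3-yl)-5-prenyl-1,4-benzoquinone. In one redox-neutral, biomimetic operation, base-induced enolization of this quinone to an ortho-quinone methide and oxa-6π electrocyclization should forge the O1–C2 bond, close the pyran and aromatize the central ring with its OH/OMe pattern in place. The quinone is built from 2,5-dichloro-1,4-benzoquinone by two indole conjugate additions, one methoxide substitution and a Stille prenylation.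

Key step: step 5

Assumption: indole, 2,5-dichloro-1,4-benzoquinone and tributyl(3-methylbut-2-en-1-yl)stannane are taken as purchasable, and both indole N–H groups are carried unprotected throughout.

**Step 1**
Reactants: 1 indole; 2 2,5-dichloro-1,4-benzoquinone
Product: 4 2,5-dichloro-3-(1H-indol-3-yl)-1,4-benzoquinone, via indolylhydroquinone 3 (not isolated)
Conditions: conc. HCl (cat.), THF, rt; then DDQ (1 equiv), rt
Reagents that add atoms: none
Why: Acid-catalysed Michael-type Friedel–Crafts addition of indole C3 to the unsubstituted β-carbon of the chloroenone (the two C–H positions of 2 are equivalent) gives hydroquinone 3, which DDQ should dehydrogenate back to the quinone.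

**Step 2**
Reactants: 4 2,5-dichloro-3-(1H-indol-3-yl)-1,4-benzoquinone; 1 indole
Product: 6 2,5-dichloro-3,6-bis(1H-indol-3-yl)-1,4-benzoquinone, via bis(indolyl)hydroquinone 5 (not isolated)
Conditions: indole (1.5 equiv), conc. H2SO4 (cat.), THF, rt to 40 °C; then DDQ (1 equiv), rt
Reagents that add atoms: none
Why: The same acid-catalysed conjugate addition/DDQ reoxidation occurs at the only remaining ring C–H (C6), whose enone carbonyl (C4=O) is not the one deactivated by the first indolyl donor, so the centrosymmetric 2,5-dichloro-3,6-diindolyl pattern should result.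

**Step 3**
Reactants: 6 2,5-dichloro-3,6-bis(1H-indol-3-yl)-1,4-benzoquinone
Product: 7 2-chloro-5-methoxy-3,6-bis(1H-indol-3-yl)-1,4-benzoquinone
Conditions: NaOMe (1.1 equiv), MeOH–THF, −20 to 0 °C, quenched at the mono-substitution stage
Reagents that add atoms: sodium methoxide, [Na+].[O-]C
Why: Nucleophilic vinylic substitution (addition–elimination) of a vinylogous acyl chloride; the two chlorides are symmetry-equivalent, so only one mono-product is possible, and the new methoxy donor (vinylogous ester) should slow the second substitution enough for one equivalent at low temperature to stop there.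

**Step 4**
Reactants: 7 2-chloro-5-methoxy-3,6-bis(1H-indol-3-yl)-1,4-benzoquinone; 8 tributyl(3-methylbut-2-en-1-yl)stannane
Product: 9 2-methoxy-3,6-bis(1H-indol-3-yl)-5-(3-methylbut-2-en-1-yl)-1,4-benzoquinone
Conditions: 8 (1.3 equiv), Pd(P(t-Bu)3)2 (5 mol %), dioxane, 90 °C, argon, dark, no base; KF work-up
Reagents that add atoms: none
Why: Stille coupling of the vinylogous acyl chloride with a neutral allylic stannane that does not add to quinone carbonyls and tolerates N–H; oxidative addition of zerovalent palladium into the activated C–Cl bond, transmetalation and reductive elimination through the less hindered terminus of the prenyl–palladium species should give the linear prenyl group, and base-free conditions keep 9 from isomerizing early.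

**Step 5**
Reactants: 9 2-methoxy-3,6-bis(1H-indol-3-yl)-5-(3-methylbut-2-en-1-yl)-1,4-benzoquinone
Product: 11 Kumbicin C (5,8-di(1H-indol-3-yl)-7-methoxy-2,2-dimethyl-2H-chromen-6-ol), via ortho-quinone methide 10 (not isolated)
Conditions: Et3N (3 equiv), degassed toluene, 90 °C, argon
Reagents that add atoms: none
Why: Triethylamine removes a proton from the prenyl CH2 (allylic and vinylogous to C1=O), and O-protonation of the dienolate gives ortho-quinone methide 10, whose C4 carbonyl, exocyclic C=C and side-chain C=C form a 1-oxatriene that undergoes thermal oxa-6π electrocyclization, forming the O–CMe2 bond and aromatizing the central ring. The closest known reaction type is the base-induced isomerization of prenyl-1,4-benzoquinones to 2,2-dimethyl-2H-chromen-6-ols (ubiquinone to ubichromenol, plastoquinone to plastochromenol), the presumed biosynthetic origin of such chromenols. The pyran ring is closed by a disrotatory six-electron electrocyclization (formally a 6-endo O–C bond formation), not by an ionic addition. No stereocenter is created, because C2 carries two methyl groups. The step needs site selectivity (ring oxygen on the carbon para to the free OH), and this is secured because only the C4 carbonyl is adjacent to the prenyl-bearing carbon, so one quinone methide and one chromene are possible, while E/Z isomers of the methide equilibrate through the quinone and drain through the Z isomer. Capture of the methide by the neighbouring indole C2 is disfavoured because it would need a 5-endo or a seven-membered closure, whereas the electrocyclization is intramolecular, pericyclic and driven by aromatization.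

**Compound list**
1 | indole | c1ccc2[nH]ccc2c1 | starting material
2 | 2,5-dichloro-1,4-benzoquinone | O=C1C(Cl)=CC(=O)C(Cl)=C1 | starting material
3 | 2,5-dichloro-3-(1H-indol-3-yl)benzene-1,4-diol | Oc1cc(Cl)c(O)c(-c2c[nH]c3ccccc23)c1Cl | intermediate (not isolated)
4 | 2,5-dichloro-3-(1H-indol-3-yl)-1,4-benzoquinone | O=C1C=C(Cl)C(=O)C(c2c[nH]c3ccccc23)=C1Cl | intermediate
5 | 2,5-dichloro-3,6-bis(1H-indol-3-yl)benzene-1,4-diol | Oc1c(Cl)c(-c2c[nH]c3ccccc23)c(O)c(Cl)c1-c1c[nH]c2ccccc12 | intermediate (not isolated)
6 | 2,5-dichloro-3,6-bis(1H-indol-3-yl)-1,4-benzoquinone | O=C1C(Cl)=C(c2c[nH]c3ccccc23)C(=O)C(Cl)=C1c1c[nH]c2ccccc12 | intermediate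
7 | 2-chloro-5-methoxy-3,6-bis(1H-indol-3-yl)-1,4-benzoquinone | COC1=C(c2c[nH]c3ccccc23)C(=O)C(Cl)=C(c2c[nH]c3ccccc23)C1=O | intermediate
8 | tributyl(3-methylbut-2-en-1-yl)stannane (prenyltributylstannane) | CCCC[Sn](CCCC)(CCCC)CC=C(C)C | starting material
9 | 2-methoxy-3,6-bis(1H-indol-3-yl)-5-(3-methylbut-2-en-1-yl)-1,4-benzoquinone | COC1=C(c2c[nH]c3ccccc23)C(=O)C(CC=C(C)C)=C(c2c[nH]c3ccccc23)C1=O | intermediate
10 | (6Z)-4-hydroxy-2,5-di(1H-indol-3-yl)-3-methoxy-6-(3-methylbut-2-en-1-ylidene)cyclohexa-2,4-dien-1-one (ortho-quinone methide, side chain syn to the ring carbonyl) | COC1=C(c2c[nH]c3ccccc23)C(=O)/C(=C\C=C(C)C)C(c2c[nH]c3ccccc23)=C1O | intermediate (not isolated)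
11 | Kumbicin C, 5,8-di(1H-indol-3-yl)-7-methoxy-2,2-dimethyl-2H-chromen-6-ol (no stereocenter) | COc1c(O)c(-c2c[nH]c3ccccc23)c2c(c1-c1c[nH]c3ccccc13)OC(C)(C)C=C2 | target

**Step count and risks**
Total steps: 5. Longest linear sequence: 5 steps (from 2).

Steps most likely to fail:

1. Step 4 (Stille prenylation). Coupling may proceed through the γ-terminus of the prenyl–palladium species and deliver the 1,1-dimethylallyl isomer. Oxidative addition into the donor-deactivated C–Cl bond may also be slow. Fallback, from 7: Stille coupling with allyltributylstannane (Pd(PPh3)4, dioxane, 90 °C), whose allyl group has no regiochemical ambiguity, should give 2-allyl-5-methoxy-3,6-bis(1H-indol-3-yl)-1,4-benzoquinone F1. Olefin cross-metathesis of F1 with excess 2-methyl-2-butene (second-generation Grubbs catalyst, CH2Cl2, 40 °C; quinones are tolerated by ruthenium carbenes) should convert allyl into prenyl and return to the route at 9.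

2. Step 3 (mono-methoxylation). The second chloride may also be displaced, giving the dimethoxyquinone, or conversion may stall through N–H deprotonation. Fallback, from 6: aqueous NaOH (2–3 equiv), THF, rt, then acidification, should give 2-chloro-5-hydroxy-3,6-bis(1H-indol-3-yl)-1,4-benzoquinone F2. This hydrolysis limits itself, because the hydroxyquinone is deprotonated at once to a delocalized vinylogous carboxylate that resists a second addition–elimination. Chemoselective O-methylation of the acidic vinylogous acid OH of F2 with trimethylsilyldiazomethane (MeOH–toluene, 0 °C) returns to the route at 7.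

3. Step 5 (quinone-to-chromenol isomerization). Deprotonation of the donor-rich quinone may be slow, or the quinone methide may be diverted by intermolecular Michael addition or by air oxidation of the electron-rich product. Fallback, from 7: hydrogenation (H2, Pd/C, NaOAc, MeOH–THF, rt) should reduce the quinone and hydrogenolyse the C–Cl bond to give 3-methoxy-2,5-bis(1H-indol-3-yl)benzene-1,4-diol F3, handled under argon. Condensation of F3 with 3-methylbut-2-enal (ethylenediammonium diacetate cat., toluene, 110 °C) should occur at the only free ring position, which is activated by the ortho OH and the para OMe. Knoevenagel-type alkylation, loss of water to the ortho-quinone methide and oxa-6π electrocyclization then close the pyran ring last and return to the route at 11.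

**Further compounds**
F1 | step 4 | 2-allyl-5-methoxy-3,6-bis(1H-indol-3-yl)-1,4-benzoquinone | COC1=C(c2c[nH]c3ccccc23)C(=O)C(CC=C)=C(c2c[nH]c3ccccc23)C1=O
F2 | step 3 | 2-chloro-5-hydroxy-3,6-bis(1H-indol-3-yl)-1,4-benzoquinone | OC1=C(c2c[nH]c3ccccc23)C(=O)C(Cl)=C(c2c[nH]c3ccccc23)C1=O
F3 | step 5 | 3-methoxy-2,5-bis(1H-indol-3-yl)benzene-1,4-diol | COc1c(O)c(-c2c[nH]c3ccccc23)cc(O)c1-c1c[nH]c2ccccc12
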